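**Retrosynthetic overview**
1. Target ⇐ sp3–sp2 Negishi coupling of the C12 alkylzinc (from a bromo acetate) with (Z)-3-iodobut-2-enoic acid; this forms C12–C13 and fixes 13Z by retention.
2. Bromo acetate ⇐ bicyclic 3-oxo-19-ester by C3 deoxygenation, ester reduction to C19–OH (auxiliary released) and acetylation.
3. Bicyclic keto ester ⇐ one-operation Mn(OAc)3/Cu(OAc)2 oxidative radical bicyclization of an acyclic (E,E)-dienyl α-methyl β-keto ester carrying (−)-8-phenylmenthyl (bonds C4–C5, then C10–C9, then C8=C17).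
4. Acyclic precursor ⇐ β-keto ester dianion + (E,E)-C11 dibromide (C1–C2 bond); the dibromide comes from geranyl bromide by one-carbon homologation, allylic oxidation and double bromination.
5. Ring order: ring A closes first and ring B second, in the same radical cascade.

Assumption: labdane numbering (C1–C20) is used for all decalins; the target is 19-acetoxylabda-8(17),13Z-dien-15-oic acid, 4S,5R,9S,10R (4α-CH3, 4β-CH2OAc, 5α-H, 9α-H, 10β-CH3).

**Step 1**
Reactants: 1 geranyl bromide; 2 (chloromethyl)(isopropoxy)dimethylsilane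
Product: 5 (3E)-4,8-dimethylnona-3,7-dien-1-ol (homogeraniol), via Grignard reagent 3 (not isolated), via homoallylsilane 4 (not isolated)
Conditions: 2, Mg, THF, reflux; then 1, CuI (5 mol %), THF, −20 → 0 °C; crude, then KF, KHCO3, 30% H2O2, MeOH/THF, rt
Reagents that add atoms: hydrogen peroxide, OO
Why: Copper-catalysed SN2 allylic cross-coupling of the silylmethyl Grignard at the primary carbon of 1 keeps the E-alkene, and Tamao–Kumada oxidation of the C–Si bond then gives the primary alcohol (nucleophilic hydroxymethylation); no stereocentre is formed.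

**Step 2**
Reactants: 5 homogeraniol
Product: 6 (2E,6E)-2,6-dimethylnona-2,6-diene-1,9-diol
Conditions: SeO2 (0.3 equiv), t-BuOOH (3 equiv), salicylic acid (0.1 equiv), CH2Cl2, 0 °C → rt
Reagents that add atoms: selenium dioxide (oxygen relay), O=[Se]=O; tert-butyl hydroperoxide (stoichiometric oxygen source), CC(C)(C)OO
Why: Sharpless SeO2/t-BuOOH allylic oxidation (ene reaction then [2,3]-sigmatropic shift) hydroxylates the (E)-methyl of the terminal isopropylidene group selectively, which fixes the E geometry of the future C5=C10 alkene.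

**Step 3**
Reactants: 6 diol
Product: 7 (2E,6E)-1,9-dibromo-2,6-dimethylnona-2,6-diene
Conditions: CBr4, PPh3 (2.4 equiv each), CH2Cl2, 0 °C
Reagents that add atoms: carbon tetrabromide, BrC(Br)(Br)Br
Why: Appel bromination converts both primary alcohols by SN2 displacement without allylic transposition or loss of alkene geometry.

**Step 4**
Reactants: 8 (−)-8-phenylmenthol [(1R,2S,5R)-5-methyl-2-(2-phenylpropan-2-yl)cyclohexan-1-ol]; 9 ethyl 2-methyl-3-oxobutanoate
Product: 10 (1R,2S,5R)-8-phenylmenthyl 2-methyl-3-oxobutanoate (C2 epimers)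
Conditions: DMAP (0.3 equiv), toluene, reflux, 4 Å MS (removal of EtOH)
Reagents that add atoms: none
Why: DMAP-catalysed transesterification of a β-keto ester through its acylketene installs the auxiliary without touching its stereocentres; the epimeric α-carbon is later planarised.

**Step 5**
Reactants: 10 auxiliary β-keto ester; 7 dibromide
Product: 12 (1R,2S,5R)-8-phenylmenthyl (6E,10E)-13-bromo-2,6,10-trimethyl-3-oxotrideca-6,10-dienoate (C2 epimers), via dianion 11 (not isolated)
Conditions: 10, NaH, THF, 0 °C; n-BuLi, 0 °C; 7 (1.2 equiv), −78 → −30 °C; aq NH4Cl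
Reagents that add atoms: none
Why: Huckin–Weiler γ-alkylation of the β-keto ester dianion, in which the allylic bromide of 7 reacts about two orders of magnitude faster than the homoallylic primary bromide at low temperature, so only the C1–C2 bond forms.

**Step 6**
Reactants: 12 acyclic keto ester
Product: 13 (1R,2S,5R)-8-phenylmenthyl 12-bromo-3-oxo-13,14,15,16-tetranorlabd-8(17)-en-19-oate (4α-CH3, 4β-CO2R, 5α-H, 9α-H, 10β-CH3)
Conditions: Mn(OAc)3·2H2O (2.2 equiv), Cu(OAc)2·H2O (1 equiv), degassed AcOH, 25 °C, 0.05 M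
Reagents that add atoms: none
Why: Snider-type oxidative free-radical polyene cyclization, in which the trivalent manganese enolate gives the C4 radical that closes ring A and then ring B by two 6-endo additions through a chair–chair array of the two E-alkenes (trans fusion, equatorial C9 side chain), the radical reacting in the rotamer with the ester anti to the ketone oxygen so that the ester ends axial (C19, cis to C20), the phenyl group of the auxiliary shielding one face of the planar radical to set the absolute configuration, and the divalent copper salt turning the tertiary C8 radical into the exocyclic 8(17)-alkene by oxidative elimination of the least hindered β-hydrogen.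

**Step 7**
Reactants: 13 bicyclic keto ester
Product: 15 (1R,2S,5R)-8-phenylmenthyl 12-bromo-13,14,15,16-tetranorlabd-8(17)-en-19-oate, via tosylhydrazone 14 (not isolated)
Conditions: TsNHNH2, EtOH, cat. AcOH, 60 °C; evaporate; catecholborane, CHCl3, 0 °C → rt; NaOAc·3H2O, reflux
Reagents that add atoms: none
Why: Caglioti–Kabalka reductive deoxygenation, in which hydride adds to the tosylhydrazone and acetate-induced loss of sulfinate and N2 leaves CH2 at C3 without touching the alkyl bromide, the hindered ester, the alkene or any stereocentre.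

**Step 8**
Reactants: 15 deoxygenated ester
Product: 16 12-bromo-13,14,15,16-tetranorlabd-8(17)-en-19-ol (4S,5R,9S,10R)
Conditions: AlH3 (from LiAlH4 + AlCl3, 3:1), THF, 0 °C → rt
Reagents that add atoms: none
Why: Alane reduces the hindered axial ester to the C19 primary alcohol far faster than it attacks a primary alkyl bromide, and it releases the auxiliary 8 for reuse; stereocentres are untouched.

**Step 9**
Reactants: 16 bromo alcohol
Product: 17 19-acetoxy-12-bromo-13,14,15,16-tetranorlabd-8(17)-ene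
Conditions: Ac2O, pyridine, DMAP (cat.), CH2Cl2, rt
Reagents that add atoms: acetic anhydride, CC(=O)OC(C)=O
Why: DMAP-catalysed acylation of the neopentyl primary alcohol; the bromide and alkene are inert.

**Step 10**
Reactants: 18 but-2-ynoic acid
Product: 19 (Z)-3-iodobut-2-enoic acid
Conditions: NaI, AcOH, 110 °C
Reagents that add atoms: sodium iodide, [Na+].[I-]
Why: Hydroiodination of the ynoic acid by conjugate addition of iodide and anti protonation gives the Z vinyl iodide (iodine cis to CO2H) stereoselectively.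

**Step 11**
Reactants: 17 bromo acetate; 19 (Z)-3-iodobut-2-enoic acid
Product: 22 19-acetoxylabda-8(17),13Z-dien-15-oic acid (target), via alkylzinc bromide 20 (not isolated), via sodium iodobutenoate 21 (not isolated)
Conditions: 17, Zn dust, LiCl, THF, 50 °C; 19, NaH, THF, 0 °C; combine, PdCl2(dppf) (5 mol %), THF/NMP, 25 → 40 °C; cold 0.5 M HCl
Reagents that add atoms: none
Why: Zinc insertion into the primary bromide gives an alkylzinc that tolerates the acetate, and Negishi sp3–sp2 cross-coupling with the pre-formed carboxylate of the Z vinyl iodide proceeds with retention of alkene geometry, so the 13Z acid is obtained directly without an ester to cleave beside the acetate.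

**Compound list**
1 | geranyl bromide, (2E)-1-bromo-3,7-dimethylocta-2,6-diene | CC(C)=CCC/C(C)=C/CBr | starting material
2 | (chloromethyl)(isopropoxy)dimethylsilane | CC(C)O[Si](C)(C)CCl | starting material
3 | (isopropoxydimethylsilyl)methylmagnesium chloride | CC(C)O[Si](C)(C)C[Mg]Cl | intermediate (not isolated)
4 | [(3E)-4,8-dimethylnona-3,7-dien-1-yl](isopropoxy)dimethylsilane | CC(C)=CCC/C(C)=C/CC[Si](C)(C)OC(C)C | intermediate (not isolated)
5 | (3E)-4,8-dimethylnona-3,7-dien-1-ol | CC(C)=CCC/C(C)=C/CCO | intermediate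
6 | (2E,6E)-2,6-dimethylnona-2,6-diene-1,9-diol | OC/C(C)=C/CC/C(C)=C/CCO | intermediate
7 | (2E,6E)-1,9-dibromo-2,6-dimethylnona-2,6-diene | BrC/C(C)=C/CC/C(C)=C/CCBr | intermediate
8 | (−)-8-phenylmenthol, (1R,2S,5R) | O[C@@H]1C[C@H](C)CC[C@H]1C(C)(C)c1ccccc1 | starting material (recovered in step 8)
9 | ethyl 2-methyl-3-oxobutanoate | CCOC(=O)C(C)C(C)=O | starting material
10 | (1R,2S,5R)-8-phenylmenthyl 2-methyl-3-oxobutanoate | CC(=O)C(C)C(=O)O[C@@H]1C[C@H](C)CC[C@H]1C(C)(C)c1ccccc1 | intermediate
11 | sodium lithium dianion of 10 | [Na+].[Li+].[CH2-]C(=O)[C-](C)C(=O)O[C@@H]1C[C@H](C)CC[C@H]1C(C)(C)c1ccccc1 | intermediate (not isolated)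
12 | (1R,2S,5R)-8-phenylmenthyl (6E,10E)-13-bromo-2,6,10-trimethyl-3-oxotrideca-6,10-dienoate | BrCC/C=C(\C)CC/C=C(\C)CCC(=O)C(C)C(=O)O[C@@H]1C[C@H](C)CC[C@H]1C(C)(C)c1ccccc1 | intermediate
13 | (1R,2S,5R)-8-phenylmenthyl 12-bromo-3-oxo-13,14,15,16-tetranorlabd-8(17)-en-19-oate | C=C1CC[C@H]2[C@@](C)(C(=O)O[C@@H]3C[C@H](C)CC[C@H]3C(C)(C)c3ccccc3)C(=O)CC[C@]2(C)[C@H]1CCBr | intermediate
14 | 3-tosylhydrazone of 13 | C=C1CC[C@H]2[C@@](C)(C(=O)O[C@@H]3C[C@H](C)CC[C@H]3C(C)(C)c3ccccc3)C(=NNS(=O)(=O)c3ccc(C)cc3)CC[C@]2(C)[C@H]1CCBr | intermediate (not isolated)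
15 | (1R,2S,5R)-8-phenylmenthyl 12-bromo-13,14,15,16-tetranorlabd-8(17)-en-19-oate | C=C1CC[C@H]2[C@@](C)(C(=O)O[C@@H]3C[C@H](C)CC[C@H]3C(C)(C)c3ccccc3)CCC[C@]2(C)[C@H]1CCBr | intermediate
16 | 12-bromo-13,14,15,16-tetranorlabd-8(17)-en-19-ol | C=C1CC[C@H]2[C@@](C)(CO)CCC[C@]2(C)[C@H]1CCBr | intermediate
17 | 19-acetoxy-12-bromo-13,14,15,16-tetranorlabd-8(17)-ene | C=C1CC[C@H]2[C@@](C)(COC(C)=O)CCC[C@]2(C)[C@H]1CCBr | intermediate
18 | but-2-ynoic acid | CC#CC(=O)O | starting material
19 | (Z)-3-iodobut-2-enoic acid | I/C(C)=C\C(=O)O | intermediate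
20 | alkylzinc bromide from 17 | C=C1CC[C@H]2[C@@](C)(COC(C)=O)CCC[C@]2(C)[C@H]1CC[Zn]Br | intermediate (not isolated)
21 | sodium (Z)-3-iodobut-2-enoate | [Na+].[O-]C(=O)/C=C(/C)I | intermediate (not isolated)
22 | 19-acetoxylabda-8(17),13Z-dien-15-oic acid | C=C1CC[C@H]2[C@@](C)(COC(C)=O)CCC[C@]2(C)[C@H]1CC/C(C)=C\C(=O)O | target

**Totals**
Total steps: 11. Longest linear sequence: 9 (steps 1, 2, 3, 5, 6, 7, 8, 9, 11); steps 4 and 10 are side branches.

**Three steps most likely to fail**

Step 6 (bicyclization). Three things are uncertain. First, the facial bias of the auxiliary without chelation; a chelating Lewis acid cannot be added because holding the ester syn to the ketone oxygen would deliver it equatorial. Second, the ratio of exocyclic to endocyclic alkene from the copper-mediated elimination. Third, the effect of the bulky ester on yield. Minor diastereomers and alkene isomers are removed on AgNO3-impregnated silica. If the sense of induction proves opposite to the shielding model, the enantiomeric auxiliary is used.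

Fallback for step 6: take the absolute configuration from a resolution instead of the auxiliary. It sets out from 9 and 7 and comes back at 16. Ethyl ester 9 is converted with NaH then n-BuLi into its sodium lithium dianion F1 and alkylated with 7 to the ethyl keto ester F2. The same Mn(OAc)3/Cu(OAc)2 cyclization, best precedented for simple alkyl esters, gives the racemic bicyclic ethyl keto ester F3. Its tosylhydrazone F4 is reduced with catecholborane to the racemic ethyl ester F5. AlH3 then gives the racemic bromo alcohol F6, which is resolved by preparative chiral SFC to 16.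

Step 7 (deoxygenation). The C3 ketone sits next to the quaternary C4 that carries the bulky axial ester, so hydrazone formation or hydride delivery may stall.

Fallback for step 7: Barton–McCombie radical deoxygenation of the C3 alcohol. The C12–Br bond would not survive tin radicals, so the bromide is masked first. The fallback sets out from 13 and comes back at 16. CsOAc in DMF at 60 °C exchanges bromide for acetate to give the acetoxy keto ester F7. NaBH4 in EtOH at 0 °C gives the 3β-alcohol F8. PhOC(S)Cl with DMAP gives the phenyl thionocarbonate F9. Bu3SnH with AIBN in toluene at 90 °C gives the deoxygenated acetoxy ester F10. LiAlH4 in refluxing THF cleaves both esters to the 12,19-diol F11 and returns the auxiliary. CBr4/PPh3 (1.05 equiv, −20 °C) then brominates only the unhindered C12 hydroxyl, the neopentyl C19 hydroxyl being inert to SN2 displacement, and gives 16.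

Step 11 (Negishi coupling with a carboxylate partner). The carboxylate may slow transmetalation, or residual acid may protonate the alkylzinc.

Fallback for step 11: couple an ester-protected partner and unmask afterwards. It sets out from 19 (with 20 made from 17 as before) and comes back at 22. Acid 19 is esterified with 2-(trimethylsilyl)ethanol (DCC, DMAP) to the iodo ester F12. Coupling with alkylzinc 20 under PdCl2(dppf) gives the silylethyl ester F13. Bu4NF buffered with AcOH in THF at 0 °C removes the silylethyl group by fluoride-induced fragmentation, leaves the neopentyl acetate, and gives 22.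

**Further compounds**
F1 | step 6 | sodium lithium dianion of ethyl 2-methyl-3-oxobutanoate | [Na+].[Li+].[CH2-]C(=O)[C-](C)C(=O)OCC
F2 | step 6 | ethyl (6E,10E)-13-bromo-2,6,10-trimethyl-3-oxotrideca-6,10-dienoate | BrCC/C=C(\C)CC/C=C(\C)CCC(=O)C(C)C(=O)OCC
F3 | step 6 | racemic ethyl 12-bromo-3-oxo-13,14,15,16-tetranorlabd-8(17)-en-19-oate | C=C1CC[C@H]2[C@@](C)(C(=O)OCC)C(=O)CC[C@]2(C)[C@H]1CCBr.C=C1CC[C@@H]2[C@](C)(C(=O)OCC)C(=O)CC[C@@]2(C)[C@@H]1CCBr
F4 | step 6 | racemic 3-tosylhydrazone of F3 | C=C1CC[C@H]2[C@@](C)(C(=O)OCC)C(=NNS(=O)(=O)c3ccc(C)cc3)CC[C@]2(C)[C@H]1CCBr.C=C1CC[C@@H]2[C@](C)(C(=O)OCC)C(=NNS(=O)(=O)c3ccc(C)cc3)CC[C@@]2(C)[C@@H]1CCBr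
F5 | step 6 | racemic ethyl 12-bromo-13,14,15,16-tetranorlabd-8(17)-en-19-oate | C=C1CC[C@H]2[C@@](C)(C(=O)OCC)CCC[C@]2(C)[C@H]1CCBr.C=C1CC[C@@H]2[C@](C)(C(=O)OCC)CCC[C@@]2(C)[C@@H]1CCBr
F6 | step 6 | racemic 12-bromo-13,14,15,16-tetranorlabd-8(17)-en-19-ol | C=C1CC[C@H]2[C@@](C)(CO)CCC[C@]2(C)[C@H]1CCBr.C=C1CC[C@@H]2[C@](C)(CO)CCC[C@@]2(C)[C@@H]1CCBr
F7 | step 7 | (1R,2S,5R)-8-phenylmenthyl 12-acetoxy-3-oxo-13,14,15,16-tetranorlabd-8(17)-en-19-oate | C=C1CC[C@H]2[C@@](C)(C(=O)O[C@@H]3C[C@H](C)CC[C@H]3C(C)(C)c3ccccc3)C(=O)CC[C@]2(C)[C@H]1CCOC(C)=O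
F8 | step 7 | (1R,2S,5R)-8-phenylmenthyl 12-acetoxy-3β-hydroxy-13,14,15,16-tetranorlabd-8(17)-en-19-oate | C=C1CC[C@H]2[C@@](C)(C(=O)O[C@@H]3C[C@H](C)CC[C@H]3C(C)(C)c3ccccc3)[C@@H](O)CC[C@]2(C)[C@H]1CCOC(C)=O
F9 | step 7 | (1R,2S,5R)-8-phenylmenthyl 12-acetoxy-3β-(phenoxythiocarbonyloxy)-13,14,15,16-tetranorlabd-8(17)-en-19-oate | C=C1CC[C@H]2[C@@](C)(C(=O)O[C@@H]3C[C@H](C)CC[C@H]3C(C)(C)c3ccccc3)[C@@H](OC(=S)Oc3ccccc3)CC[C@]2(C)[C@H]1CCOC(C)=O
F10 | step 7 | (1R,2S,5R)-8-phenylmenthyl 12-acetoxy-13,14,15,16-tetranorlabd-8(17)-en-19-oate | C=C1CC[C@H]2[C@@](C)(C(=O)O[C@@H]3C[C@H](C)CC[C@H]3C(C)(C)c3ccccc3)CCC[C@]2(C)[C@H]1CCOC(C)=O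
F11 | step 7 | 13,14,15,16-tetranorlabd-8(17)-ene-12,19-diol | C=C1CC[C@H]2[C@@](C)(CO)CCC[C@]2(C)[C@H]1CCO
F12 | step 11 | 2-(trimethylsilyl)ethyl (Z)-3-iodobut-2-enoate | C[Si](C)(C)CCOC(=O)/C=C(/C)I
F13 | step 11 | 2-(trimethylsilyl)ethyl 19-acetoxylabda-8(17),13Z-dien-15-oate | C=C1CC[C@H]2[C@@](C)(COC(C)=O)CCC[C@]2(C)[C@H]1CC/C(C)=C\C(=O)OCC[Si](C)(C)C
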